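I will judge this flask by one number read from its own run, so the run comes first.

| setting | gamma | flask |
|---|---|---|
| E | 1.8 M | 1.8 M |
| remark | the very flask that is asked about, followed so far |  |
| time |  | 12 h |
gamma run (percent of the E charged)

| time / h | Q / % | Z / % |
|---|---|---|
| 0.333 | 92.8 | 91.4 |
| 0.833 | 94.9 | 94.0 |
| 1.50 | 95.0 | 94.0 |
| 2.50 | 94.7 | 93.8 |
| 4.00 | 95.1 | 94.3 |

(standard deviation of a reading: 0.3 percentage points)
* the Q and Z together standing at 12 h, as a percentage of the E charged
* concentration of Q in solution at 12 h, in percent of saturation
- in percentages every species weighs as the E in it: one L counts as two
- in percentages every species weighs as the E in it: one G counts as three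
- for Q the Z are counted in
- as a solid, counted per litre of solution: Z
- the numbers in the tables scatter by 0.3 percentage points (one standard deviation)
- steps under discussion: Z <-> Q; 2 E -> L; E -> Q; E + L -> G

What does the run show? In the gamma run, Q averages 94.9% over the four readings from 0.833 h on, so 5.07% of the E charged stands outside Q; call this w, the lost share. A mean of four readings carries a scatter of 0.15 percentage points.

Is it a plateau? Q rose 2.1 points between the first two readings, then 0.2 points up to 4.00 h, against a scatter of 0.3 points.

But can w grow later? The listed steps that make L and G take E, and the flat Q readings of the gamma run give no sign of E still going to Q; Q itself goes on to Z, which is counted in Q. So I commit to y as one minus w, 94.9%.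

The forecast says 94.9% and 100%, holding that “the listed steps offer no route from these back to E or Q”. Its y comes from the same readings as mine.

The flask gives 94.9% and 100%.

    Z ⇌ Q, rate k1*(cs1 - [Q]) while solid is left; crystals form when [Q] > cs1 (solubility = 19.0 mM, k = 0.610 /min)
    2 E → L (k = 0.00540 /M/min)
    E → Q (k = 0.200 /min)
    E + L → G (k = 0.0500 /M/min)

At 12.0 h this flask holds L and G together at 5.10%, against the 5.07% read from the gamma run as w, and the neighbour flask read at 8.0 h holds 5.10%. At the start, the path from E to Q uses E ten times as fast as the path from 2 E to L. In this flask E already stands at 0% by 1.20 h, and L and G stay at these values up to 120 h. A charge of 3.56 M of E, twice this flask's, is the nearest above it at which y has moved by 5 points.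

(The earlier runs and the new flask stem from a simulated flask for substances that don't exist.)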